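Two things were asked of these flasks: a row of end yields and the shape of that row.

the same everywhere: starting material 0.80 M (in portions, 4)

| run | partner | initiator | remark | time |
|---|---|---|---|---|
| south-west | 1.6 M | 40 mM | run made earlier; portions every 6.0 min |  |
| south-east | 1.6 M | 60 mM | run made earlier; portions every 6.0 min |  |
| Friday's | 1.60 M | 80 mM | the portions of starting material follow each other after 6.0 min, the first at the start | 1.0 h |
| Monday's | 1.60 M | 80 mM | the portions of starting material follow each other after 10 min, the first at the start | 1.0 h |
| Tuesday's | 1.60 M | 80 mM | the portions of starting material follow each other after 15 min, the first at the start | 1.0 h |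
| Saturday's | 1.60 M | 80 mM | the portions of starting material follow each other after 25 min, the first at the start | 1.0 h |

- amount of product at the end, in percent of the starting material charged for Friday's, Monday's, Tuesday's, Saturday's, in this order
- the course of these numbers from the first flask to the last (falls all the way / falls, then rises / hardly changes / rises, then falls / rises all the way)

- what was read earlier has a scatter of 0.5 percentage points, one standard deviation
- percentages count the whole charge, also what has not yet gone in
- "hardly changes" means that all values lie within two and a half points (for a concentration: within two and a half percent of the largest)

| run | time / min | product / % | starting material / % |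
|---|---|---|---|
| south-west | 10.0 | 50.1 | 0 |
| south-west | 20.0 | 99.0 | 0 |
| south-west | 30.0 | 99.0 | 0 |
| south-west | 40.0 | 99.4 | 0.3 |
| south-west | 50.0 | 98.8 | 0.5 |
| south-west | 60.0 | 98.2 | 0 |
| south-west | 80.0 | 98.6 | 0.4 |
| south-east | 4.00 | 25.6 | 0 |
| south-east | 12.0 | 49.9 | 0 |
| south-east | 20.0 | 98.1 | 0 |
| south-east | 30.0 | 97.0 | 0 |
| south-east | 40.0 | 98.7 | 0 |
| south-east | 60.0 | 98.5 | 0.8 |
| south-east | 80.0 | 97.6 | 0 |

(each reading ± 0.5 percentage points)

The earlier runs first told me how fast a portion goes. In the south-east run, product read 25.6% at 4.00 min, about a quarter of the charge, and starting material read 0%. So that first portion had turned into product before the next one came. In the south-west run, product reached 99.0% at 20.0 min and still read 98.6% at 80.0 min. Product thus stopped growing when the additions stopped, as expected of a limiting reagent: partner stood at twice the starting material.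

The question for each flask was therefore whether its last portion lands inside the run. I divided the time of the last addition, the interval τ times one less than the number of portions n, by the run length t, and for Saturday's this gave the pure number 1.25. This feed ratio φ has no time left in it, and above one the last portion falls outside the run. Friday's gave 0.300, Monday's 0.500 and Tuesday's 0.750, each below one. Saturday's stood above one: its last portion was due at 75.0 min, after the end at 60 min, so 3 portions went in and the ceiling was 75.0% of the charge. The simulated runs made their last addition at 18.0 min, so I had to assume that later portions go as fast. I expected Friday's, Monday's and Tuesday's near the plateau, Saturday's just below its ceiling, and a falling row.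

The forecast gave 97.3%, 97.3%, 97.3% and 73%, a course that falls all the way, with Saturday's low “so only three go in”.

The flasks gave 97.6%, 96.3%, 94.7% and 69.9%, a course that falls all the way.

    initiator → 2 initiating radical (k = 1.20 × 10⁻⁴ /s)
    starting material + initiating radical ⇌ chain carrier (K = 6200 /M, k = 1120 /M/s)
    partner + chain carrier → product + initiating radical (k = 12500 /M/s)
    2 chain carrier → ended chains (k = 9.00 × 10⁶ /M/s)

Saturday's, at φ = 1.25, ended at 69.9%, under its ceiling of 75.0%. The 5.1 percentage points under that ceiling went to ended chains, which stood at 5.07%: without the step that forms them, Saturday's ended at 75.0%. That step is a part only, 17% of what is missing from a full yield; the remainder is the joint work of the portioned addition and the length of the run. Saturday's charge given at once reached 99.9% by 60 min. Saturday's flask itself, carried on to 10.0 h, had its φ fall to 0.125, below one, so its last portion landed inside the run, and product stood at 92.1%.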